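**Remark on the chemistry:** sugar positions are cited as C1–C5/O2–O5 of L-arabinose and carbocycle positions as ring C1–C6 (C1 = alkynyl carbon, C6 = the carbinol next to it). The open-chain precursor 19, the cyclised silyl ether 21 and 22 were compared centre by centre (C2/C3/C4 of 19 become ring C5/C4/C3; bromine cis to the chain) and agree, so no structure needed correction. The precursor keeps its TBS ether, acetate and free tertiary alcohol; the refinements concern how it is reached and the buffered final desilylation.

## Structural features

22 is a single carbocycle, a cyclohexene (ring C1–C6), whose alkene carbon C1 carries a 7-hydroxy-7-methyl-3-methylideneoct-5-en-1-ynyl chain. C2=C1–C≡C–C(=CH2) is therefore a cross-conjugated dienyne, continued through one CH2 group into an (E)-alkene and a tertiary allylic alcohol. The other four ring carbons are contiguous oxygen-bearing stereocentres: C3 (acetate, S), C4 (methyl ether, R), C5 and C6 (free hydroxyls, both S), with C3/C4 cis, C4/C5 trans and C5/C6 cis. Fragile points are the secondary allylic acetate (migration, ionisation, elimination), the acid-labile tertiary allylic alcohol, the 1,3-enyne and skipped diene, and the allylic C6 carbinol. The real difficulty is twofold. Four neighbouring oxygens must end in three different states (acetyl, methyl, free, free), and the fully substituted alkene carbon C1 must be bonded both to the alkyne and to C6, with the C6 hydroxyl cis to the C5 oxygen. The key step exploits that C6, C5, C4, C3 and C2 have the constitution and configuration of C1–C5 of an L-arabino pentose. An aldehyde at C6 and a metallated alkene carbon C1 (metal cis to the C3 chain) can then close the C1–C6 bond, forming the ring and the last stereocentre with the whole side chain already attached.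

## Logic of the disconnections

**22 ⇒ 21.** The O–Si bond on the C5 oxygen is cut. This oxygen sits α to the carbonyl carbon of the ring-forming step and must be protected and non-chelating there, whereas the C6 hydroxyl is born free and the tertiary hydroxyl needs no mask. The skeleton is not simplified, but the end game shrinks to one deprotection. The forward step must remove a hindered secondary silyl ether without moving the acetate to the neighbouring hydroxyls and without ionising the tertiary allylic alcohol.

**21 ⇒ 19 (through 20).** The ring bond C1–C6 is cut. The cyclohexene opens to an acyclic chain in which ring C6 is a formyl carbon and ring C1 carries bromine. The only ring and the C6 stereocentre disappear, and the three remaining stereocentres form a pentose-type triad with the side chain untouched. The forward step must generate a carbon nucleophile at the bromoalkene (20) beside an aldehyde, an ester and a free hydroxyl. It needs the bromine cis to the oxygenated chain and must place the C6 hydroxyl cis to the C5 silyloxy group.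

**19 ⇒ 18.** The C=O of the formyl group is replaced by two C–S bonds. The other chain terminus has also been an aldehyde, so the two ends can be told apart only if this one stays masked. Releasing it last also keeps the epimerisable α-silyloxy aldehyde short-lived. The hydrolysis must attack sulfur only and spare the dienyne, acetate and silyl ether.

**18 ⇒ 17 + 7.** The C(sp2)–C(sp) bond between the brominated alkene carbon and the alkyne is cut. This is the convergent cut: 17 holds every stereocentre and 7 holds the whole unsaturated side chain. The coupling must replace only the bromine trans to the chain, so that the cis bromine needed for step 14 remains.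

**17 ⇒ 16 ⇒ 15.** The C=CBr2 bond is cut back to the aldehyde 16, and that is traced to the primary alcohol 15. The chain returns to five carbons, the size of a pentose. The oxidation must respect the dithiane and the α-acetoxy centre, and the olefination must run without base.

**15 ⇒ 14 ⇒ 13.** The two C–S bonds of 15 are cut and the C1–O5 bond is restored, giving the pyranose 14. Adding the anomeric O–benzyl bond gives 13. In a pyranoside O5 is tied up in the ring and the secondary hydroxyls are fixed in space, which makes them distinguishable. The forward steps are a hydrogenolysis, run before any sulfur is present, and a ring-opening thioacetalisation mild enough for silyl ether and acetate.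

**13 ⇒ 12 ⇒ 9 (through 10 and 11).** The O3–CH3 bond is cut to give 12. The O4–acyl and O2–Si bonds are then cut to give the triol 9. O3 and O4 are the only cis diol of 9. A cyclic orthoester across them (10) leaves O2 alone for silylation (11) and then opens to the ester on the axial O4. Three hydroxyls are thus differentiated in one operation. The methylation of O3 must be non-basic, otherwise the acetate would migrate.

**9 ⇒ 8.** The anomeric C–O bond to benzyl is cut. The glycoside locks the pyranose form with a group removable by hydrogenolysis. The forward step relies on thermodynamic control for the axial β-glycoside.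

**7 ⇒ 6 ⇒ 4 + 5.** The alkyne C–H of 7 is traced to the C–Si bond of 6. The C(sp2)–C(sp) bond of 6 is then cut to the 2-bromodiene 4 and 5. The coupling must take place at an unactivated 2-bromoalkene without touching the skipped diene.

**4 ⇒ 2 + 3, 2 ⇒ 1.** The bond between the allylic CH2 and the (E)-alkene carbon is cut, giving the alkenylboronate 2 and 3. The C–B bond of 2 is then cut back to 1. Syn borylation of the alkyne fixes the E geometry, and 3 supplies both the CH2 and the vinylic bromide used next. The coupling must occur at the allylic and not the vinylic bromide of 3.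

## Other disconnections considered

**Alternative 1:** The cut is the ring C2–C3 bond, leading back to the hex-5-enopyranoside A2, obtainable from D-galactose A3 in about five steps.
- **Forward key step:** catalytic Hg(OCOCF3)2 in aqueous acetone adds water across the exocyclic enol ether. The hemiketal collapses to a ring-opened mercurio-ketone aldehyde, and an intramolecular aldol reaction closes the cyclohexanone A1 (ketone at C1, hydroxyl at C3).
- **In its favour:** the C4, C5 and C6 oxygens come unchanged from the hexose. The new C3 hydroxyl is expected trans to the C5 oxygen, which is the configuration needed. On security of the C6 configuration this route is the better one, since no diastereoselective C–C bond formation decides it.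
- **Against it here:** A1 has neither the C1=C2 alkene nor the side chain. As a β-hydroxy ketone it tends to eliminate towards C2=C3, the wrong alkene. The chain would have to be added as the acetylide of 7 to the C1 ketone, and the tertiary carbinol then dehydrated towards C2 beside the C3 acetate. Finally the acetonide would have to be hydrolysed by acid next to a tertiary allylic alcohol and an enyne.
- **Comparison:** structurally it secures more stereocentres from the chiral pool. Mechanistically its ring closure is catalytic, though in a toxic mercury salt, which is no better than stoichiometric CrCl2 (equal). In step economy it is not shorter, about five or six steps after the ring closure against one in the chosen plan, and those late steps are the uncertain ones.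

**Alternative 2:** The cuts are the C4–O and C5–O bonds of an oxirane that stands for the trans C4-OMe/C5-OH pair, leading back to the achiral alkynyl quinone monoketal A5.
- **Forward key step:** Ph3COOH deprotonated by NaN(SiMe3)2 in the presence of a diisopropyl tartrate adds as a peroxide anion to the unsubstituted C4=C5 enone alkene. Ring closure of the enolate onto the O–O bond gives the epoxy enone A4, with face selection by the tartrate-bound sodium peroxide.
- **In its favour:** the full carbon skeleton comes from an aromatic precursor in a few robust steps, and the side chain is joined at the most tolerant stage. The absolute configuration comes from a reagent. In step count up to the ring with side chain this route is better than the chosen plan.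
- **Against it here:** A4 holds two of the four stereocentres. Still needed are a face-selective reduction of the C3 ketone and methanolysis of the oxirane at C4 and not C5 (not secured, and acidic beside a tertiary allylic silyl ether). Also needed are hydrolysis of the ketal to a C6 enone (a γ-acyloxy enone prone to aromatise), reduction cis to C5-OH, and mono-acetylation of C3-OH. The enantioselectivity for a C1-alkynyl substrate is not assured.
- **Comparison:** on paper the longest line is about equal or somewhat shorter (equal or better on step economy). The chosen plan sets one stereocentre after ring formation where this route must set three by substrate control, so it is better on stereochemical security and on differentiation of the oxygens.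

**Alternative 3:** The cut is the C1=C2 double bond, leading back to the acyclic diene A7. A7 is derived from A3 by zinc-mediated fragmentation of a 6-iodo pyranoside to a hex-5-enal and addition of a 2-(alkoxymethyl)vinyl metal.
- **Forward key step:** the second-generation Grubbs catalyst loads at the monosubstituted vinyl group and closes onto the 1,1-disubstituted alkene by [2+2] cycloaddition and cycloreversion, giving the cyclohexene A6.
- **In its favour:** this is among the most dependable ways to close a cyclohexene. It is catalytic and tolerant of acetate and acetal, and the ring closure creates no stereocentre. On robustness of the ring-forming event and on metal load it is better than the chosen plan. It uses the same pentose-type triad for C3–C5.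
- **Against it here:** an enyne cannot be carried through metathesis, so C1 bears only a protected hydroxymethyl group. After ring closure come ether cleavage, oxidation to the enal, one-carbon homologation to the alkyne (usually basic, a danger to the acetate), coupling with 4, and acid removal of the acetonide. The C6 configuration still arises from addition of an alkenyl metal to an α-alkoxy aldehyde, now intermolecular, so the stereochemical question of the chosen key step is not avoided (equal).
- **Comparison:** the route is clearly longer, and the side chain is built on the sensitive ring rather than carried through it.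

Key step: step 14

## Route

**Step 1**
Reactants: 1 2-methylbut-3-yn-2-ol
Product: 2 (E)-2-methyl-4-(4,4,5,5-tetramethyl-1,3,2-dioxaborolan-2-yl)but-3-en-2-ol
Conditions: CuCl (5 mol%), NaOtBu (10 mol%), Xantphos (5 mol%), B2pin2, MeOH, THF, rt
Reagents that add atoms: bis(pinacolato)diboron, CC1(C)OB(OC1(C)C)B1OC(C)(C)C(C)(C)O1
Why: Copper-catalysed formal hydroboration of a terminal alkyne: a Cu–Bpin species adds syn with boron on the unhindered terminal carbon and methanol protonates the alkenylcopper, which should give the (E)-alkenylboronate; the free tertiary hydroxyl is tolerated.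

**Step 2**
Reactants: 2 (E)-2-methyl-4-(4,4,5,5-tetramethyl-1,3,2-dioxaborolan-2-yl)but-3-en-2-ol; 3 2,3-dibromopropene (2.5 equiv)
Product: 4 (3E)-6-bromo-2-methylhepta-3,6-dien-2-ol
Conditions: Pd(PPh3)4 (3 mol%), K2CO3, THF/H2O (10:1), 40 °C
Reagents that add atoms: none
Why: Suzuki–Miyaura allyl–alkenyl coupling: zerovalent palladium inserts into the allylic C–Br bond of 3 far faster than into the vinylic one, the 2-bromo-π-allyl complex is symmetrical at its termini so no regiochemical question arises, and the alkenyl group transfers with retention of the (E) geometry. The excess of 3 keeps the vinylic bromide of the product from competing.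

**Step 3**
Reactants: 4 (3E)-6-bromo-2-methylhepta-3,6-dien-2-ol; 5 trimethylsilylacetylene
Product: 6 (3E)-2-methyl-6-methylidene-8-(trimethylsilyl)oct-3-en-7-yn-2-ol
Conditions: PdCl2(PPh3)2 (3 mol%), CuI (5 mol%), iPr2NH, THF, 50 °C, sealed vessel
Reagents that add atoms: none
Why: Sonogashira coupling of a 2-bromo-1-alkene with a terminal alkyne; the silyl group blocks the second alkyne terminus and the skipped diene and tertiary alcohol are spectators.

**Step 4**
Reactants: 6 (3E)-2-methyl-6-methylidene-8-(trimethylsilyl)oct-3-en-7-yn-2-ol
Product: 7 (3E)-2-methyl-6-methylideneoct-3-en-7-yn-2-ol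
Conditions: K2CO3 (cat.), MeOH, 0 °C to rt
Reagents that add atoms: none
Why: Carbonate-catalysed methanolysis of the alkynyl C–Si bond is fast and selective; 7 is used promptly because terminal 1,3-enynes polymerise on standing.

**Step 5**
Reactants: 8 L-arabinose
Product: 9 benzyl β-L-arabinopyranoside
Conditions: BnOH, HCl (anhydrous, cat.), 50 °C; crystallisation
Reagents that add atoms: benzyl alcohol, OCc1ccccc1
Why: Fischer glycosidation under thermodynamic control: the β-pyranoside with its axial benzyloxy group (anomeric effect) should predominate and crystallise; the ring stereocentres are those of 8.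

**Step 6**
Reactants: 9 benzyl β-L-arabinopyranoside
Product: 12 benzyl 4-O-acetyl-2-O-(tert-butyldimethylsilyl)-β-L-arabinopyranoside, via 3,4-orthoacetate 10 (not isolated), via 2-O-silyl 3,4-orthoacetate 11 (not isolated)
Conditions: (i) MeC(OMe)3, camphorsulfonic acid (cat.), MeCN, rt, then Et3N, evaporation; (ii) TBSCl, imidazole, 4-dimethylaminopyridine (cat.), DMF, 40 °C; (iii) AcOH/H2O (4:1), rt
Reagents that add atoms: trimethyl orthoacetate, CC(OC)(OC)OC; tert-butyldimethylsilyl chloride, CC(C)(C)[Si](C)(C)Cl; water, O
Why: Only the cis-3,4-diol of 9 can span a five-membered orthoester, so O2 is the single free hydroxyl left for silylation. Mild aqueous acid then opens the dioxolan-2-ylium ion through the hemiorthoester to the ester on the axial oxygen O4, the established regiochemistry for cis axial/equatorial diols, and frees O3; a secondary TBS ether survives brief aqueous acetic acid.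

**Step 7**
Reactants: 12 benzyl 4-O-acetyl-2-O-(tert-butyldimethylsilyl)-β-L-arabinopyranoside
Product: 13 benzyl 4-O-acetyl-2-O-(tert-butyldimethylsilyl)-3-O-methyl-β-L-arabinopyranoside
Conditions: MeOTf, 2,6-di-tert-butyl-4-methylpyridine, CH2Cl2, 0 °C to rt
Reagents that add atoms: methyl trifluoromethanesulfonate, COS(=O)(=O)C(F)(F)F
Why: O-Methylation with methyl triflate and a hindered pyridine base is the standard way to methylate partially acylated sugars without acyl migration, because no alkoxide is formed; silyl ether and glycoside are inert.

**Step 8**
Reactants: 13 benzyl 4-O-acetyl-2-O-(tert-butyldimethylsilyl)-3-O-methyl-β-L-arabinopyranoside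
Product: 14 4-O-acetyl-2-O-(tert-butyldimethylsilyl)-3-O-methyl-L-arabinopyranose (anomeric mixture)
Conditions: H2 (1 atm), 10% Pd/C, EtOAc, rt
Reagents that add atoms: none
Why: Hydrogenolysis of the anomeric benzyl group gives the hemiacetal; it is placed before any sulfur enters the molecule so the catalyst is not poisoned, and acetate, silyl and methyl ethers are untouched.

**Step 9**
Reactants: 14 4-O-acetyl-2-O-(tert-butyldimethylsilyl)-3-O-methyl-L-arabinopyranose
Product: 15 4-O-acetyl-2-O-(tert-butyldimethylsilyl)-3-O-methyl-L-arabinose propane-1,3-diyl dithioacetal (2-substituted 1,3-dithiane with free O5 hydroxyl)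
Conditions: HS(CH2)3SH, BF3·OEt2, CH2Cl2, −40 to −10 °C
Reagents that add atoms: propane-1,3-dithiol, SCCCS
Why: Lewis-acid thioacetalisation of a lactol: the first C–S bond forms at the anomeric carbon and endocyclic C1–O5 cleavage to the thionium ion is driven by intramolecular capture by the second thiol, so the acyclic dithiane with a free primary hydroxyl should result. Low temperature protects the TBS ether and disfavours acid-catalysed acetyl migration to O5.

**Step 10**
Reactants: 15 4-O-acetyl-2-O-(tert-butyldimethylsilyl)-3-O-methyl-L-arabinose propane-1,3-diyl dithioacetal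
Product: 16 4-O-acetyl-2-O-(tert-butyldimethylsilyl)-3-O-methyl-L-arabino-pentodialdose 1-(propane-1,3-diyl dithioacetal)
Conditions: SO3·pyridine, DMSO, iPr2NEt, CH2Cl2, 0 °C; used crude
Reagents that add atoms: none
Why: Parikh–Doering oxidation with activated DMSO converts the primary alcohol to the aldehyde without oxidising the dithiane sulfur atoms; the hindered amine at 0 °C limits epimerisation of the α-acetoxy centre.

**Step 11**
Reactants: 16 4-O-acetyl-2-O-(tert-butyldimethylsilyl)-3-O-methyl-L-arabino-pentodialdose 1-(propane-1,3-diyl dithioacetal)
Product: 17 4-O-acetyl-6,6-dibromo-2-O-(tert-butyldimethylsilyl)-5,6-dideoxy-3-O-methyl-L-arabino-hex-5-enose propane-1,3-diyl dithioacetal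
Conditions: CBr4, PPh3, Zn, CH2Cl2, rt (reagent preformed); then 16, 0 °C to rt
Reagents that add atoms: carbon tetrabromide, BrC(Br)(Br)Br
Why: Ramirez dibromoolefination (first stage of the Corey–Fuchs sequence): preformed Ph3P=CBr2 undergoes a Wittig reaction with the aldehyde under essentially neutral conditions. The zinc variant avoids free Ph3PBr2, which could attack the silyl ether or the dithiane.

**Step 12**
Reactants: 17 4-O-acetyl-6,6-dibromo-2-O-(tert-butyldimethylsilyl)-5,6-dideoxy-3-O-methyl-L-arabino-hex-5-enose propane-1,3-diyl dithioacetal; 7 (3E)-2-methyl-6-methylideneoct-3-en-7-yn-2-ol (1.1 equiv, slow addition)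
Product: 18 propane-1,3-diyl dithioacetal of aldehyde 19 (1,3-dithiane; (Z)-bromoenyne with bromine cis to the oxygenated chain)
Conditions: PdCl2(dppf) (5 mol%), CuI (10 mol%), iPr2NH, THF (degassed), rt
Reagents that add atoms: none
Why: Sonogashira coupling of a 1,1-dibromo-1-alkene: zerovalent palladium inserts selectively into the less hindered C–Br bond trans to the alkyl chain, so mono-alkynylation should leave the bromine cis to the chain. The vinylic C–Br bond reacts faster than the deactivated, α-alkoxy-substituted allylic acetate can ionise, and slow addition of 7 guards against a second coupling.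

**Step 13**
Reactants: 18 propane-1,3-diyl dithioacetal of aldehyde 19
Product: 19 (2R,3S,4S,5Z,11E)-4-(acetyloxy)-6-bromo-2-[(tert-butyldimethylsilyl)oxy]-13-hydroxy-3-methoxy-13-methyl-9-methylidenetetradeca-5,11-dien-7-ynal
Conditions: MeI (excess), CaCO3, MeCN/H2O (9:1), 40 °C, dark; used without storage
Reagents that add atoms: water, O
Why: Alkylative hydrolysis of the dithiane: S-methylation makes sulfur a leaving group, water captures the thionium ion and a second methylation releases the aldehyde. The reagent touches neither dienyne, bromoalkene, acetate nor silyl ether, and CaCO3 buffers the HI formed.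

**Step 14**
Reactants: 19 (2R,3S,4S,5Z,11E)-4-(acetyloxy)-6-bromo-2-[(tert-butyldimethylsilyl)oxy]-13-hydroxy-3-methoxy-13-methyl-9-methylidenetetradeca-5,11-dien-7-ynal
Product: 21 (1S,4S,5S,6S)-5-[(tert-butyldimethylsilyl)oxy]-4-hydroxy-3-[(5E)-7-hydroxy-7-methyl-3-methylideneoct-5-en-1-yn-1-yl]-6-methoxycyclohex-2-en-1-yl acetate, via alkenylchromium dichloride 20 (not isolated)
Conditions: CrCl2 (8 equiv), NiCl2 (2 mol%), DMSO (degassed, 0.005 M), rt; aqueous NH4Cl work-up
Reagents that add atoms: none
Why: Nozaki–Hiyama–Kishi reaction: CrCl2 reduces NiCl2 to zerovalent nickel, which inserts into the C–Br bond of the bromoenyne with retention of alkene geometry and hands the alkenyl group to trivalent chromium to give 20, while the nickel re-enters the cycle. The C–Cr bond of 20 adds to the aldehyde, the only group in the molecule that an alkenylchromium reagent attacks (acetate, free tertiary alcohol, alkyne and skipped diene are spectators), and so forms the ring C1–C6 bond; the closest known reaction type is the chromium/nickel-mediated cyclisation of haloalkene aldehydes to cyclic allylic alcohols. The ring closes in the 6-exo-trig mode, which is possible only because the bromine, and hence the chromium, stands cis to the oxygenated chain, as the trans-selective coupling of step 12 leaves it. The new stereocentre (ring C6) is controlled by the adjacent silyloxy-bearing carbon: in the half-chair-like transition state the OTBS group and the neighbouring OMe are pseudo-equatorial, the C–OTBS bond lies anti to the forming C–C bond (Felkin–Anh) and the chromium-bound carbonyl oxygen is pseudo-axial, which places the hydroxyl cis to the silyloxy group. The bulky, non-chelating silyl ether keeps the aldehyde out of an α-chelate that would favour the trans isomer. High dilution suppresses intermolecular addition, and the low nickel loading suppresses homocoupling of the alkenyl bromide and nickel-mediated reaction at the alkyne.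

**Step 15**
Reactants: 21 (1S,4S,5S,6S)-5-[(tert-butyldimethylsilyl)oxy]-4-hydroxy-3-[(5E)-7-hydroxy-7-methyl-3-methylideneoct-5-en-1-yn-1-yl]-6-methoxycyclohex-2-en-1-yl acetate
Product: 22 (1S,4S,5S,6R)-4,5-dihydroxy-3-[(5E)-7-hydroxy-7-methyl-3-methylideneoct-5-en-1-yn-1-yl]-6-methoxycyclohex-2-en-1-yl acetate
Conditions: HF·pyridine, pyridine, THF, 0 °C to rt
Reagents that add atoms: none
Why: Fluoride cleaves the secondary TBS ether through formation of the strong Si–F bond. Buffering with extra pyridine keeps the medium too weakly acidic to ionise the tertiary allylic alcohol and not basic enough for the acetate to migrate to the freed hydroxyls; no stereocentre is touched.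

## Compound list

1 | 2-methylbut-3-yn-2-ol | CC(C)(O)C#C | starting material
2 | (E)-2-methyl-4-(4,4,5,5-tetramethyl-1,3,2-dioxaborolan-2-yl)but-3-en-2-ol | CC(C)(O)/C=C/B1OC(C)(C)C(C)(C)O1 | intermediate
3 | 2,3-dibromopropene | C=C(Br)CBr | starting material
4 | (3E)-6-bromo-2-methylhepta-3,6-dien-2-ol | CC(C)(O)/C=C/CC(Br)=C | intermediate
5 | trimethylsilylacetylene | C[Si](C)(C)C#C | starting material
6 | (3E)-2-methyl-6-methylidene-8-(trimethylsilyl)oct-3-en-7-yn-2-ol | CC(C)(O)/C=C/CC(=C)C#C[Si](C)(C)C | intermediate
7 | (3E)-2-methyl-6-methylideneoct-3-en-7-yn-2-ol | CC(C)(O)/C=C/CC(=C)C#C | intermediate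
8 | L-arabinose | O=C[C@H](O)[C@@H](O)[C@@H](O)CO | starting material
9 | benzyl β-L-arabinopyranoside | c1ccccc1CO[C@@H]1[C@H](O)[C@@H](O)[C@@H](O)CO1 | intermediate
10 | benzyl 3,4-O-(1-methoxyethylidene)-β-L-arabinopyranoside (either configuration at the orthoester carbon) | c1ccccc1CO[C@@H]1[C@H](O)[C@H]2OC(C)(OC)O[C@H]2CO1 | intermediate
11 | benzyl 2-O-(tert-butyldimethylsilyl)-3,4-O-(1-methoxyethylidene)-β-L-arabinopyranoside | c1ccccc1CO[C@@H]1[C@H](O[Si](C)(C)C(C)(C)C)[C@H]2OC(C)(OC)O[C@H]2CO1 | intermediate
12 | benzyl 4-O-acetyl-2-O-(tert-butyldimethylsilyl)-β-L-arabinopyranoside | c1ccccc1CO[C@@H]1[C@H](O[Si](C)(C)C(C)(C)C)[C@@H](O)[C@@H](OC(C)=O)CO1 | intermediate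
13 | benzyl 4-O-acetyl-2-O-(tert-butyldimethylsilyl)-3-O-methyl-β-L-arabinopyranoside | c1ccccc1CO[C@@H]1[C@H](O[Si](C)(C)C(C)(C)C)[C@@H](OC)[C@@H](OC(C)=O)CO1 | intermediate
14 | 4-O-acetyl-2-O-(tert-butyldimethylsilyl)-3-O-methyl-L-arabinopyranose (anomeric mixture) | OC1[C@H](O[Si](C)(C)C(C)(C)C)[C@@H](OC)[C@@H](OC(C)=O)CO1 | intermediate
15 | 4-O-acetyl-2-O-(tert-butyldimethylsilyl)-3-O-methyl-L-arabinose propane-1,3-diyl dithioacetal | S1CCCSC1[C@H](O[Si](C)(C)C(C)(C)C)[C@@H](OC)[C@@H](OC(C)=O)CO | intermediate
16 | 4-O-acetyl-2-O-(tert-butyldimethylsilyl)-3-O-methyl-L-arabino-pentodialdose 1-(propane-1,3-diyl dithioacetal) | S1CCCSC1[C@H](O[Si](C)(C)C(C)(C)C)[C@@H](OC)[C@@H](OC(C)=O)C=O | intermediate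
17 | 4-O-acetyl-6,6-dibromo-2-O-(tert-butyldimethylsilyl)-5,6-dideoxy-3-O-methyl-L-arabino-hex-5-enose propane-1,3-diyl dithioacetal | S1CCCSC1[C@H](O[Si](C)(C)C(C)(C)C)[C@@H](OC)[C@@H](OC(C)=O)C=C(Br)Br | intermediate
18 | propane-1,3-diyl dithioacetal of 19 (2-substituted 1,3-dithiane, (Z)-bromoenyne, (E)-alkene) | S1CCCSC1[C@H](O[Si](C)(C)C(C)(C)C)[C@@H](OC)[C@@H](OC(C)=O)/C=C(\Br)C#CC(=C)C/C=C/C(C)(C)O | intermediate
19 | (2R,3S,4S,5Z,11E)-4-(acetyloxy)-6-bromo-2-[(tert-butyldimethylsilyl)oxy]-13-hydroxy-3-methoxy-13-methyl-9-methylidenetetradeca-5,11-dien-7-ynal | O=C[C@H](O[Si](C)(C)C(C)(C)C)[C@@H](OC)[C@@H](OC(C)=O)/C=C(\Br)C#CC(=C)C/C=C/C(C)(C)O | intermediate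
20 | alkenylchromium dichloride from 19 (CrCl2 in place of bromine, alkene geometry retained) | O=C[C@H](O[Si](C)(C)C(C)(C)C)[C@@H](OC)[C@@H](OC(C)=O)/C=C(\[Cr](Cl)Cl)C#CC(=C)C/C=C/C(C)(C)O | intermediate
21 | (1S,4S,5S,6S)-5-[(tert-butyldimethylsilyl)oxy]-4-hydroxy-3-[(5E)-7-hydroxy-7-methyl-3-methylideneoct-5-en-1-yn-1-yl]-6-methoxycyclohex-2-en-1-yl acetate | C=C(C#CC1=C[C@H](OC(C)=O)[C@H](OC)[C@@H](O[Si](C)(C)C(C)(C)C)[C@H]1O)C/C=C/C(C)(C)O | intermediate
22 | (1S,4S,5S,6R)-4,5-dihydroxy-3-[(5E)-7-hydroxy-7-methyl-3-methylideneoct-5-en-1-yn-1-yl]-6-methoxycyclohex-2-en-1-yl acetate (CNP0546270.2) | C=C(C#CC1=C[C@H](OC(C)=O)[C@H](OC)[C@@H](O)[C@H]1O)C/C=C/C(C)(C)O | target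

## Step count and risk

Total step count: 15 (steps 1–4 side chain, steps 5–11 sugar fragment, steps 12–15 after union of the fragments).
Longest linear sequence: 11 steps (steps 5–15, from 8).

**Step 14 (key step).** The most likely failure is poor facial selectivity in the addition to the aldehyde. The tether restricts the Felkin–Anh arrangement, and a half-chair with the two ring oxygens pseudo-axial could compete. Reduction of the C–Br bond without ring closure is a secondary risk if the alkenylchromium is protonated first. Fallback, from 19 back to 21: the cyclisation is run as in step 14 and the unwanted stereoisomer, the C6 epimer of 21 F1, is not discarded. It is oxidised, alone or mixed with 21, with MnO2 in CH2Cl2 to the ring C6 ketone F2. F2 is reduced at once by a Corey–Bakshi–Shibata reduction ((S)-2-methyl-CBS-oxazaborolidine, catecholborane, toluene, −78 °C; the alkynyl-substituted alkene carbon taken as the large group), so that C6 is set by the catalyst. F2 is a γ-acetoxy enone that can eliminate and aromatise, so it must be kept neutral and cold and not stored.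

**Step 9.** The conditions must stay mild for the silyl ether, so the endocyclic C1–O5 cleavage may stall at the cyclic thioglycoside stage. Forcing it risks loss of the silyl group and acid-catalysed acetyl migration to O5. Fallback, from 9 back to 15: the orthoester 10 is benzylated instead of silylated (NaH, BnBr, DMF) to the 2-O-benzyl orthoacetate F3. Aqueous acetic acid opens F3 to benzyl 4-O-acetyl-2-O-benzyl-β-L-arabinopyranoside F4. Methylation as in step 7 gives its 3-O-methyl ether F5. Hydrogenolysis removes both benzyl groups to give 4-O-acetyl-3-O-methyl-L-arabinopyranose F6. With no silyl ether present the thioacetalisation can be pushed (BF3·OEt2, 0 °C) to the 2,5-diol dithiane F7. TBSOTf/2,6-lutidine silylates both hydroxyls to the 2,5-bis-silyl ether F8, and buffered HF·pyridine at 0 °C removes only the primary silyl ether, returning to 15.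

**Step 13.** The slow hydrolysis of a hindered dithiane may expose the dienyne, the tertiary allylic alcohol and the newly formed α-silyloxy aldehyde to long reaction times, with decomposition or epimerisation. Fallback, from 17 back to 19: the dithiane is hydrolysed before the side chain is attached, when only a gem-dibromoalkene, an acetate and a silyl ether are present (MeI/CaCO3, or PhI(OCOCF3)2 in aqueous MeCN if sluggish). This gives the dibromoalkene aldehyde F9. F9 is then coupled with 7 under the conditions of step 12 with Et3N as base, which gives 19 directly.

**Step 12.** Over-coupling at the second bromine and slowing of the catalyst by the two thioether sulfur atoms are the likely problems; copper-mediated alkyne dimerisation would consume 7. Fallback, from 7 and 17 back to 18: 7 is converted with Bu3SnOMe (toluene, 60 °C) into the alkynylstannane F10. F10 is joined to 17 by a Stille coupling (Pd2(dba)3, tri(2-furyl)phosphine, toluene). This is free of copper and amine and is a known trans-selective coupling of 1,1-dibromoalkenes.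

**Step 2.** Competing oxidative addition at the vinylic bromide of the product (double coupling) and base-induced loss of the allylic bromide of 3 are the likely problems. Fallback, from 3 back to 4: copper-catalysed substitution of the allylic bromide of 3 by vinylmagnesium bromide (CuI cat., THF, −20 °C) gives 2-bromopenta-1,4-diene F11. Cross-metathesis of F11 with an excess of 2-methylbut-3-en-2-ol (second-generation Hoveyda–Grubbs catalyst, CH2Cl2, 40 °C) gives 4. The 2-bromoalkene is inert to the ruthenium carbene and the tertiary allylic alcohol partner favours the (E)-alkene.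

## Further compounds

F1 | step 14 | (1S,4R,5S,6S)-5-[(tert-butyldimethylsilyl)oxy]-4-hydroxy-3-[(5E)-7-hydroxy-7-methyl-3-methylideneoct-5-en-1-yn-1-yl]-6-methoxycyclohex-2-en-1-yl acetate (C6 epimer of 21) | C=C(C#CC1=C[C@H](OC(C)=O)[C@H](OC)[C@@H](O[Si](C)(C)C(C)(C)C)[C@@H]1O)C/C=C/C(C)(C)O
F2 | step 14 | ring C6 ketone corresponding to 21 (cyclohex-2-en-1-one with the alkynyl group at the α-carbon) | C=C(C#CC1=C[C@H](OC(C)=O)[C@H](OC)[C@@H](O[Si](C)(C)C(C)(C)C)C1=O)C/C=C/C(C)(C)O
F3 | step 9 | benzyl 2-O-benzyl-3,4-O-(1-methoxyethylidene)-β-L-arabinopyranoside | c1ccccc1CO[C@@H]1[C@H](OCc2ccccc2)[C@H]2OC(C)(OC)O[C@H]2CO1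
F4 | step 9 | benzyl 4-O-acetyl-2-O-benzyl-β-L-arabinopyranoside | c1ccccc1CO[C@@H]1[C@H](OCc2ccccc2)[C@@H](O)[C@@H](OC(C)=O)CO1
F5 | step 9 | benzyl 4-O-acetyl-2-O-benzyl-3-O-methyl-β-L-arabinopyranoside | c1ccccc1CO[C@@H]1[C@H](OCc2ccccc2)[C@@H](OC)[C@@H](OC(C)=O)CO1
F6 | step 9 | 4-O-acetyl-3-O-methyl-L-arabinopyranose | OC1[C@H](O)[C@@H](OC)[C@@H](OC(C)=O)CO1
F7 | step 9 | 4-O-acetyl-3-O-methyl-L-arabinose propane-1,3-diyl dithioacetal | S1CCCSC1[C@H](O)[C@@H](OC)[C@@H](OC(C)=O)CO
F8 | step 9 | 4-O-acetyl-2,5-bis-O-(tert-butyldimethylsilyl)-3-O-methyl-L-arabinose propane-1,3-diyl dithioacetal | S1CCCSC1[C@H](O[Si](C)(C)C(C)(C)C)[C@@H](OC)[C@@H](OC(C)=O)CO[Si](C)(C)C(C)(C)C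
F9 | step 13 | 4-O-acetyl-6,6-dibromo-2-O-(tert-butyldimethylsilyl)-5,6-dideoxy-3-O-methyl-aldehydo-L-arabino-hex-5-enose | O=C[C@H](O[Si](C)(C)C(C)(C)C)[C@@H](OC)[C@@H](OC(C)=O)C=C(Br)Br
F10 | step 12 | (3E)-2-methyl-6-methylidene-8-(tributylstannyl)oct-3-en-7-yn-2-ol | CC(C)(O)/C=C/CC(=C)C#C[Sn](CCCC)(CCCC)CCCC
F11 | step 2 | 2-bromopenta-1,4-diene | C=CCC(Br)=C
A1 | alternative 1 | 3-hydroxy-4-methoxy-5,6-O-isopropylidenecyclohexanone (ketone at ring C1) | O=C1C[C@H](O)[C@H](OC)[C@H]2OC(C)(C)O[C@@H]12
A2 | alternative 1 | methyl 6-deoxy-3,4-O-isopropylidene-2-O-methyl-β-L-arabino-hex-5-enopyranoside | CO[C@H]1OC(=C)[C@@H]2OC(C)(C)O[C@@H]2[C@H]1OC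
A3 | alternative 1 | D-galactose | O=C[C@H](O)[C@@H](O)[C@@H](O)[C@H](O)CO
A4 | alternative 2 | 4,5-epoxy enone with ketone at ring C3 and dimethyl ketal at ring C6 carrying the triethylsilyl-protected side chain | O=C1C=C(C#CC(=C)C/C=C/C(C)(C)O[Si](CC)(CC)CC)C(OC)(OC)[C@@H]2O[C@H]12
A5 | alternative 2 | 3-alkynyl-4,4-dimethoxycyclohexa-2,5-dien-1-one carrying the triethylsilyl-protected side chain (quinone monoketal) | O=C1C=CC(OC)(OC)C(C#CC(=C)C/C=C/C(C)(C)O[Si](CC)(CC)CC)=C1
A6 | alternative 3 | cyclohexene with 4-methoxybenzyloxymethyl group at ring C1, acetate at C3, methyl ether at C4 and 5,6-O-isopropylidene acetal | COc1ccc(COCC2=C[C@H](OC(C)=O)[C@H](OC)[C@H]3OC(C)(C)O[C@@H]23)cc1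
A7 | alternative 3 | acyclic 1,7-diene: 3-acetoxy-4-methoxy-5,6-O-isopropylidene chain with a vinyl group at one end and a 2-(4-methoxybenzyloxymethyl)vinyl group at the other | C=C[C@H](OC(C)=O)[C@H](OC)[C@H]1OC(C)(C)O[C@H]1C(=C)COCc1ccc(OC)cc1
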